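**Retrosynthetic overview**
1. The ten-membered ring is closed last. The C9–C10 bond comes from a ligand-controlled Ni/Cr closure of a (Z)-α-iodoenoate onto the C9 aldehyde (new step). It sets C9 and keeps the C1=C10 geometry.
2. The iodoenoate comes from a cis-epoxy aldehyde by iodo-Wittig. The aldehyde comes from Sharpless epoxidation of a (Z,Z)-dienol (ring oxirane, C2/C3), and the dienol from a copper-mediated alkenyl–alkenyl coupling at C3–C4.
3. The C8 ester comes from Mitsunobu inversion by (2S,3S)-epoxyangelic acid. Its side-chain oxirane is made separately by Sharpless epoxidation of angelyl alcohol.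
4. The α-methylene-γ-lactone and C7/C8 come from a zinc Barbier coupling of a 3-(bromomethyl)butenolide and TBSOCH2CHO. The butenolide comes from ring-closing metathesis.
5. C6 comes from Sharpless kinetic resolution of hex-1-en-4-yn-3-ol. Ring order: butenolide/lactone, then ring oxirane, then ten-membered carbocycle.

Assumption: atom labels C1–C15 follow germacrane numbering (C6–O lactone, C14 ester carbon, C15 ring methyl). The target is taken exactly as in the SMILES: 2R,3S,6R,7S,8S,9S,2'S,3'S, C1=C10 E, C4=C5 Z (both cis within the ring).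

**Step 1**
Reactants: 1 acrolein; 2 prop-1-yn-1-ylmagnesium bromide
Product: 3 (±)-hex-1-en-4-yn-3-ol
Conditions: THF, −78 → 0 °C; then H2O
Reagents that add atoms: none
Why: 1,2-addition of an alkynyl Grignard reagent to an enal; the hard nucleophile attacks the carbonyl carbon and the carbinol (future C6) is racemic at this stage.

**Step 2**
Reactants: 3 (±)-hex-1-en-4-yn-3-ol
Product: 4 (3S)-hex-1-en-4-yn-3-ol
Conditions: Ti(OiPr)4 (10 mol %), (+)-(R,R)-DIPT (15 mol %), tBuOOH (0.6 equiv), 4 Å sieves, CH2Cl2, −20 °C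
Reagents that add atoms: none
Why: Sharpless kinetic resolution; with the (R,R)-tartrate the (R)-carbinol is epoxidised at its vinyl group much faster, so the (S)-alcohol, which carries the C6 configuration of the target, is recovered in high ee at about 55 % conversion.

**Step 3**
Reactants: 4 (3S)-hex-1-en-4-yn-3-ol
Product: 6 (3S,4Z)-5-iodohexa-1,4-dien-3-ol, via cyclic alkenylaluminate 5 (not isolated)
Conditions: NaAlH2(OCH2CH2OMe)2, THF, 0 → 23 °C; then iodine, −78 → 0 °C; then H2O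
Reagents that add atoms: iodine, [I][I]
Why: Alkoxide-directed trans-hydroalumination of the propargylic alcohol puts aluminium on the distal alkyne carbon inside a five-membered ring, and iodinolysis with retention gives only the Z iodide, which fixes the C4=C5 geometry.

**Step 4**
Reactants: 6 (3S,4Z)-5-iodohexa-1,4-dien-3-ol; 7 2-(bromomethyl)prop-2-enoic acid
Product: 8 (3S,4Z)-5-iodohexa-1,4-dien-3-yl 2-(bromomethyl)prop-2-enoate
Conditions: iPrN=C=NiPr, DMAP (5 mol %), CH2Cl2, −10 °C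
Reagents that add atoms: none
Why: Steglich esterification activates the acid, not the bis-allylic carbinol, so C6 keeps its configuration; low temperature and little DMAP spare the allylic bromide.

**Step 5**
Reactants: 8 (3S,4Z)-5-iodohexa-1,4-dien-3-yl 2-(bromomethyl)prop-2-enoate
Product: 9 (5S)-3-(bromomethyl)-5-[(1Z)-2-iodoprop-1-en-1-yl]furan-2(5H)-one
Conditions: second-generation Grubbs catalyst (5 mol %), CH2Cl2 (10 mM), 40 °C
Reagents that add atoms: none
Why: Ring-closing metathesis; the ruthenium carbene loads on the monosubstituted vinyl group and closes onto the acrylate alkene to give the five-membered butenolide, while the trisubstituted iodoalkene is inert.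

**Step 6**
Reactants: 9 (5S)-3-(bromomethyl)-5-[(1Z)-2-iodoprop-1-en-1-yl]furan-2(5H)-one; 10 {[tert-butyl(dimethyl)silyl]oxy}acetaldehyde
Product: 12 (4R,5S)-4-[(1R)-2-{[tert-butyl(dimethyl)silyl]oxy}-1-hydroxyethyl]-5-[(1Z)-2-iodoprop-1-en-1-yl]-3-methylideneoxolan-2-one, via allylzinc bromide 11 (not isolated)
Conditions: Zn dust, THF–sat. aq NH4Cl, 0 → 23 °C
Reagents that add atoms: none
Why: Zinc Barbier allylation at the γ-carbon (C7) through a chair Zimmerman–Traxler state; attack anti to the C6 alkenyl group sets C7 (trans lactone), the ring-locked E-type allylzinc gives the anti adduct (C8 = R, corrected in step 10), and the alkene moves to the exocyclic position while the unactivated alkenyl iodide is untouched.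

**Step 7**
Reactants: 13 methyl angelate
Product: 14 (2Z)-2-methylbut-2-en-1-ol
Conditions: iBu2AlH (2.2 equiv), CH2Cl2, −78 °C; then H2O
Reagents that add atoms: none
Why: 1,2-reduction of an enoate by diisobutylaluminium hydride; the Z geometry is not touched.

**Step 8**
Reactants: 14 (2Z)-2-methylbut-2-en-1-ol
Product: 15 [(2R,3S)-2,3-dimethyloxiran-2-yl]methanol
Conditions: Ti(OiPr)4 (10 mol %), (−)-(S,S)-DIPT (12 mol %), tBuOOH, 4 Å sieves, CH2Cl2, −20 °C
Reagents that add atoms: tert-butyl hydroperoxide, CC(C)(C)OO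
Why: Katsuki–Sharpless epoxidation; the (S,S)-tartrate delivers oxygen to the face that gives 2R,3S, and the Z alkene places CH2OH and the C3 methyl cis on the oxirane.

**Step 9**
Reactants: 15 [(2R,3S)-2,3-dimethyloxiran-2-yl]methanol
Product: 17 (2S,3S)-2,3-dimethyloxirane-2-carboxylic acid, via epoxy aldehyde 16 (not isolated)
Conditions: TEMPO (20 mol %), PhI(OAc)2 (2.2 equiv), MeCN–H2O, 23 °C
Reagents that add atoms: water, O
Why: Oxoammonium (TEMPO/PhI(OAc)2) oxidation through the aldehyde hydrate; no bond at a stereocentre is broken, and the C2 descriptor changes from R to S only because the substituent ranking changes.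

**Step 10**
Reactants: 12 (4R,5S)-4-[(1R)-2-{[tert-butyl(dimethyl)silyl]oxy}-1-hydroxyethyl]-5-[(1Z)-2-iodoprop-1-en-1-yl]-3-methylideneoxolan-2-one; 17 (2S,3S)-2,3-dimethyloxirane-2-carboxylic acid
Product: 18 (1S)-2-{[tert-butyl(dimethyl)silyl]oxy}-1-{(2S,3S)-2-[(1Z)-2-iodoprop-1-en-1-yl]-4-methylidene-5-oxooxolan-3-yl}ethyl (2S,3S)-2,3-dimethyloxirane-2-carboxylate
Conditions: PPh3, DIAD, toluene, 0 → 23 °C
Reagents that add atoms: none
Why: Mitsunobu esterification; the carboxylate of the fairly acidic acid 17 displaces the C8 alkoxyphosphonium ion in an SN2 step, so C8 is inverted from R to the required S as the ester bond forms, under neutral conditions that spare the oxirane, the iodide and the α-methylene lactone.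

**Step 11**
Reactants: 19 prop-2-yn-1-ol
Product: 21 (2Z)-3-(tributylstannyl)prop-2-en-1-ol, via cyclic alkenylaluminate 20 (not isolated)
Conditions: LiAlH4, THF, 0 → 23 °C; then Bu3SnOTf, −78 °C; then H2O
Reagents that add atoms: tributyltin trifluoromethanesulfonate, CCCC[Sn](CCCC)(CCCC)OS(=O)(=O)C(F)(F)F
Why: Alkoxide-directed trans-hydroalumination followed by aluminium-to-tin exchange with retention gives the Z stannane only.

**Step 12**
Reactants: 18 (1S)-2-{[tert-butyl(dimethyl)silyl]oxy}-1-{(2S,3S)-2-[(1Z)-2-iodoprop-1-en-1-yl]-4-methylidene-5-oxooxolan-3-yl}ethyl (2S,3S)-2,3-dimethyloxirane-2-carboxylate; 21 (2Z)-3-(tributylstannyl)prop-2-en-1-ol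
Product: 22 (1S)-2-{[tert-butyl(dimethyl)silyl]oxy}-1-{(2R,3S)-2-[(1Z,3Z)-5-hydroxy-2-methylpenta-1,3-dien-1-yl]-4-methylidene-5-oxooxolan-3-yl}ethyl (2S,3S)-2,3-dimethyloxirane-2-carboxylate
Conditions: Cu(O2CC4H3S) (copper thiophene-2-carboxylate, 1.5 equiv), NMP, 0 → 23 °C
Reagents that add atoms: none
Why: Liebeskind copper-mediated Stille-type coupling; tin-to-copper exchange and coupling proceed with retention at both alkenes (C3–C4 bond, Z,Z diene), and leaving out palladium avoids ionising the allylic lactone carbon–oxygen bond.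

**Step 13**
Reactants: 22 (1S)-2-{[tert-butyl(dimethyl)silyl]oxy}-1-{(2R,3S)-2-[(1Z,3Z)-5-hydroxy-2-methylpenta-1,3-dien-1-yl]-4-methylidene-5-oxooxolan-3-yl}ethyl (2S,3S)-2,3-dimethyloxirane-2-carboxylate
Product: 23 (1S)-2-{[tert-butyl(dimethyl)silyl]oxy}-1-[(2R,3S)-2-{(1Z)-2-[(2S,3R)-3-(hydroxymethyl)oxiran-2-yl]prop-1-en-1-yl}-4-methylidene-5-oxooxolan-3-yl]ethyl (2S,3S)-2,3-dimethyloxirane-2-carboxylate
Conditions: Ti(OiPr)4 (0.3 equiv), (−)-(S,S)-DIPT (0.36 equiv), tBuOOH (2 equiv), 4 Å sieves, CH2Cl2, −20 °C, 48 h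
Reagents that add atoms: tert-butyl hydroperoxide, CC(C)(C)OO
Why: Katsuki–Sharpless epoxidation; only the alkene of the titanium-bound allylic alcohol reacts, the (S,S)-tartrate sets C2 = R and C3 = S, the Z alkene becomes the cis oxirane, and the product of minor-face attack is a separable diastereomer.

**Step 14**
Reactants: 23 (1S)-2-{[tert-butyl(dimethyl)silyl]oxy}-1-[(2R,3S)-2-{(1Z)-2-[(2S,3R)-3-(hydroxymethyl)oxiran-2-yl]prop-1-en-1-yl}-4-methylidene-5-oxooxolan-3-yl]ethyl (2S,3S)-2,3-dimethyloxirane-2-carboxylate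
Product: 24 (1S)-2-{[tert-butyl(dimethyl)silyl]oxy}-1-[(2R,3S)-2-{(1Z)-2-[(2S,3S)-3-formyloxiran-2-yl]prop-1-en-1-yl}-4-methylidene-5-oxooxolan-3-yl]ethyl (2S,3S)-2,3-dimethyloxirane-2-carboxylate
Conditions: TEMPO (10 mol %), PhI(OAc)2 (1.2 equiv), CH2Cl2, 0 → 23 °C
Reagents that add atoms: none
Why: Oxoammonium oxidation of the primary alcohol stops at the aldehyde in dry CH2Cl2 and is base-free, so the cis-epoxy aldehyde does not epimerise.

**Step 15**
Reactants: 24 (1S)-2-{[tert-butyl(dimethyl)silyl]oxy}-1-[(2R,3S)-2-{(1Z)-2-[(2S,3S)-3-formyloxiran-2-yl]prop-1-en-1-yl}-4-methylidene-5-oxooxolan-3-yl]ethyl (2S,3S)-2,3-dimethyloxirane-2-carboxylate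
Product: 25 (1S)-2-{[tert-butyl(dimethyl)silyl]oxy}-1-[(2R,3S)-2-{(1Z)-2-{(2S,3R)-3-[(1Z)-2-iodo-3-methoxy-3-oxoprop-1-en-1-yl]oxiran-2-yl}prop-1-en-1-yl}-4-methylidene-5-oxooxolan-3-yl]ethyl (2S,3S)-2,3-dimethyloxirane-2-carboxylate
Conditions: Ph3P=CHCO2Me, N-iodosuccinimide, CH2Cl2, −20 °C, 30 min; then 24, −20 → 23 °C
Reagents that add atoms: methyl (triphenylphosphoranylidene)acetate, COC(=O)C=P(c1ccccc1)(c1ccccc1)c1ccccc1; N-iodosuccinimide, O=C1CCC(=O)N1I
Why: Wittig olefination by the stabilised α-iodo ylide places the oxirane carbon trans to the ester and cis to iodine (Z iodoenoate), which is the C1=C10 geometry needed once iodine is replaced by C9; from here all compounds are kept below 30 °C because they are cis-dialkenyl oxiranes.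

**Step 16**
Reactants: 25 (1S)-2-{[tert-butyl(dimethyl)silyl]oxy}-1-[(2R,3S)-2-{(1Z)-2-{(2S,3R)-3-[(1Z)-2-iodo-3-methoxy-3-oxoprop-1-en-1-yl]oxiran-2-yl}prop-1-en-1-yl}-4-methylidene-5-oxooxolan-3-yl]ethyl (2S,3S)-2,3-dimethyloxirane-2-carboxylate
Product: 26 (1S)-2-hydroxy-1-[(2R,3S)-2-{(1Z)-2-{(2S,3R)-3-[(1Z)-2-iodo-3-methoxy-3-oxoprop-1-en-1-yl]oxiran-2-yl}prop-1-en-1-yl}-4-methylidene-5-oxooxolan-3-yl]ethyl (2S,3S)-2,3-dimethyloxirane-2-carboxylate
Conditions: HF·pyridine, pyridine, THF, 0 °C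
Reagents that add atoms: none
Why: Fluoride cleavage of the primary silyl ether; the pyridine buffer protects the allylic oxirane, and the hindered α-quaternary acyl group is slow to migrate from O8 to O9.

**Step 17**
Reactants: 26 (1S)-2-hydroxy-1-[(2R,3S)-2-{(1Z)-2-{(2S,3R)-3-[(1Z)-2-iodo-3-methoxy-3-oxoprop-1-en-1-yl]oxiran-2-yl}prop-1-en-1-yl}-4-methylidene-5-oxooxolan-3-yl]ethyl (2S,3S)-2,3-dimethyloxirane-2-carboxylate
Product: 27 (1S)-2-oxo-1-[(2R,3S)-2-{(1Z)-2-{(2S,3R)-3-[(1Z)-2-iodo-3-methoxy-3-oxoprop-1-en-1-yl]oxiran-2-yl}prop-1-en-1-yl}-4-methylidene-5-oxooxolan-3-yl]ethyl (2S,3S)-2,3-dimethyloxirane-2-carboxylate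
Conditions: TEMPO (20 mol %), PhI(OAc)2 (1.3 equiv), CH2Cl2, 23 °C; used crude
Reagents that add atoms: none
Why: Base-free oxoammonium oxidation gives the α-acyloxy aldehyde without epimerising C8.

**Step 18**
Reactants: 27 (1S)-2-oxo-1-[(2R,3S)-2-{(1Z)-2-{(2S,3R)-3-[(1Z)-2-iodo-3-methoxy-3-oxoprop-1-en-1-yl]oxiran-2-yl}prop-1-en-1-yl}-4-methylidene-5-oxooxolan-3-yl]ethyl (2S,3S)-2,3-dimethyloxirane-2-carboxylate
Product: 29 target CNP0291485.3 methyl (2R,3S,6R,7S,8S,9S,1(10)E,4Z)-2,3-epoxy-8-{[(2S,3S)-2,3-dimethyloxiran-2-yl]carbonyloxy}-9-hydroxygermacra-1(10),4,11(13)-trien-12,6-olid-14-oate, via alkenylchromium sulfonamidate 28 (not isolated)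
Conditions: CrCl2 (4 equiv), (S)-N-[2-(4-isopropyl-4,5-dihydrooxazol-2-yl)-6-methylphenyl]methanesulfonamide (4.4 equiv), Et3N (4.4 equiv), NiCl2(2,9-dimethyl-1,10-phenanthroline) (5 mol %), MeCN–THF, 27 added by syringe pump to 2 mM, 23 °C; then H2O
Reagents that add atoms: none
Why: Proposed new method: a ligand-controlled Ni/Cr ring closure in which a (Z)-α-iodo-α,β-unsaturated ester bearing a γ,δ-oxirane, rather than a simple alkenyl iodide, is the donor; zerovalent nickel (formed from the NiCl2 complex by CrCl2) inserts into the weak, electron-poor carbon–iodine bond at C10 with retention, and the alkenyl group passes to trivalent chromium as the kinetically inert σ-alkenyl species 28; this species is kept carbon-bound rather than as an O-bound allenolate because the sulfonamide–oxazoline chelate occupies the sites the ester oxygen would need, and it then adds to the tethered C9 aldehyde, closing the ten-membered ring with C2 and C9 cis on C1=C10 and giving directly a β-substituted Morita–Baylis–Hillman-type carbinol that amine or phosphine catalysis cannot deliver; the (S)-ligand is assigned to shield the Re face, so Si-face attack sets C9 = S against the Felkin preference of the α-acyloxy aldehyde, high dilution suppresses dimers, and the esters, both oxiranes and the α-methylene lactone are expected to tolerate CrCl2 at 23 °C; closest known reaction type: Nozaki–Hiyama–Kishi alkenyl iodide–aldehyde macrocyclisation and its sulfonamide-ligand asymmetric intermolecular version.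

**Compound list**
1 | acrolein | C=CC=O | starting material
2 | prop-1-yn-1-ylmagnesium bromide | CC#C[Mg]Br | starting material
3 | (±)-hex-1-en-4-yn-3-ol | C=CC(O)C#CC | intermediate
4 | (3S)-hex-1-en-4-yn-3-ol | C=C[C@H](O)C#CC | intermediate
5 | sodium cyclic alkenylaluminate from 4 (five-membered O–Al–C4=C5–C6 ring, two 2-methoxyethoxy groups on aluminium, C6 as in 4) | [Na+].C=C[C@@H]1O[Al-](OCCOC)(OCCOC)C(C)=C1 | intermediate
6 | (3S,4Z)-5-iodohexa-1,4-dien-3-ol | C=C[C@H](O)/C=C(/C)I | intermediate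
7 | 2-(bromomethyl)prop-2-enoic acid | C=C(CBr)C(=O)O | starting material
8 | (3S,4Z)-5-iodohexa-1,4-dien-3-yl 2-(bromomethyl)prop-2-enoate | C=C(CBr)C(=O)O[C@@H](C=C)/C=C(/C)I | intermediate
9 | (5S)-3-(bromomethyl)-5-[(1Z)-2-iodoprop-1-en-1-yl]furan-2(5H)-one | O=C1O[C@H](/C=C(/C)I)C=C1CBr | intermediate
10 | {[tert-butyl(dimethyl)silyl]oxy}acetaldehyde | O=CCO[Si](C)(C)C(C)(C)C | starting material
11 | allylzinc bromide from 9 (ZnBr in place of Br) | O=C1O[C@H](/C=C(/C)I)C=C1C[Zn]Br | intermediate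
12 | (4R,5S)-4-[(1R)-2-{[tert-butyl(dimethyl)silyl]oxy}-1-hydroxyethyl]-5-[(1Z)-2-iodoprop-1-en-1-yl]-3-methylideneoxolan-2-one | C=C1C(=O)O[C@H](/C=C(/C)I)[C@H]1[C@@H](O)CO[Si](C)(C)C(C)(C)C | intermediate
13 | methyl angelate (methyl (2Z)-2-methylbut-2-enoate) | C/C=C(/C)C(=O)OC | starting material
14 | (2Z)-2-methylbut-2-en-1-ol | C/C=C(/C)CO | intermediate
15 | [(2R,3S)-2,3-dimethyloxiran-2-yl]methanol | OC[C@@]1(C)O[C@H]1C | intermediate
16 | (2S,3S)-2,3-dimethyloxirane-2-carbaldehyde | O=C[C@@]1(C)O[C@H]1C | intermediate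
17 | (2S,3S)-2,3-dimethyloxirane-2-carboxylic acid | OC(=O)[C@@]1(C)O[C@H]1C | intermediate
18 | (1S)-2-{[tert-butyl(dimethyl)silyl]oxy}-1-{(2S,3S)-2-[(1Z)-2-iodoprop-1-en-1-yl]-4-methylidene-5-oxooxolan-3-yl}ethyl (2S,3S)-2,3-dimethyloxirane-2-carboxylate | C=C1C(=O)O[C@H](/C=C(/C)I)[C@H]1[C@H](OC(=O)[C@@]2(C)O[C@H]2C)CO[Si](C)(C)C(C)(C)C | intermediate
19 | prop-2-yn-1-ol | C#CCO | starting material
20 | lithium cyclic alkenylaluminate from 19 (five-membered O–AlH2–CH=CH–CH2 ring) | [Li+].[AlH2-]1OCC=C1 | intermediate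
21 | (2Z)-3-(tributylstannyl)prop-2-en-1-ol | OC/C=C\[Sn](CCCC)(CCCC)CCCC | intermediate
22 | (1S)-2-{[tert-butyl(dimethyl)silyl]oxy}-1-{(2R,3S)-2-[(1Z,3Z)-5-hydroxy-2-methylpenta-1,3-dien-1-yl]-4-methylidene-5-oxooxolan-3-yl}ethyl (2S,3S)-2,3-dimethyloxirane-2-carboxylate | C=C1C(=O)O[C@H](/C=C(/C)\C=C/CO)[C@H]1[C@H](OC(=O)[C@@]2(C)O[C@H]2C)CO[Si](C)(C)C(C)(C)C | intermediate
23 | (1S)-2-{[tert-butyl(dimethyl)silyl]oxy}-1-[(2R,3S)-2-{(1Z)-2-[(2S,3R)-3-(hydroxymethyl)oxiran-2-yl]prop-1-en-1-yl}-4-methylidene-5-oxooxolan-3-yl]ethyl (2S,3S)-2,3-dimethyloxirane-2-carboxylate | C=C1C(=O)O[C@H](/C=C(/C)[C@@H]2O[C@@H]2CO)[C@H]1[C@H](OC(=O)[C@@]2(C)O[C@H]2C)CO[Si](C)(C)C(C)(C)C | intermediate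
24 | (1S)-2-{[tert-butyl(dimethyl)silyl]oxy}-1-[(2R,3S)-2-{(1Z)-2-[(2S,3S)-3-formyloxiran-2-yl]prop-1-en-1-yl}-4-methylidene-5-oxooxolan-3-yl]ethyl (2S,3S)-2,3-dimethyloxirane-2-carboxylate | C=C1C(=O)O[C@H](/C=C(/C)[C@@H]2O[C@@H]2C=O)[C@H]1[C@H](OC(=O)[C@@]2(C)O[C@H]2C)CO[Si](C)(C)C(C)(C)C | intermediate
25 | (1S)-2-{[tert-butyl(dimethyl)silyl]oxy}-1-[(2R,3S)-2-{(1Z)-2-{(2S,3R)-3-[(1Z)-2-iodo-3-methoxy-3-oxoprop-1-en-1-yl]oxiran-2-yl}prop-1-en-1-yl}-4-methylidene-5-oxooxolan-3-yl]ethyl (2S,3S)-2,3-dimethyloxirane-2-carboxylate | C=C1C(=O)O[C@H](/C=C(/C)[C@@H]2O[C@@H]2/C=C(/C(=O)OC)I)[C@H]1[C@H](OC(=O)[C@@]2(C)O[C@H]2C)CO[Si](C)(C)C(C)(C)C | intermediate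
26 | (1S)-2-hydroxy-1-[(2R,3S)-2-{(1Z)-2-{(2S,3R)-3-[(1Z)-2-iodo-3-methoxy-3-oxoprop-1-en-1-yl]oxiran-2-yl}prop-1-en-1-yl}-4-methylidene-5-oxooxolan-3-yl]ethyl (2S,3S)-2,3-dimethyloxirane-2-carboxylate | C=C1C(=O)O[C@H](/C=C(/C)[C@@H]2O[C@@H]2/C=C(/C(=O)OC)I)[C@H]1[C@H](OC(=O)[C@@]2(C)O[C@H]2C)CO | intermediate
27 | (1S)-2-oxo-1-[(2R,3S)-2-{(1Z)-2-{(2S,3R)-3-[(1Z)-2-iodo-3-methoxy-3-oxoprop-1-en-1-yl]oxiran-2-yl}prop-1-en-1-yl}-4-methylidene-5-oxooxolan-3-yl]ethyl (2S,3S)-2,3-dimethyloxirane-2-carboxylate | C=C1C(=O)O[C@H](/C=C(/C)[C@@H]2O[C@@H]2/C=C(/C(=O)OC)I)[C@H]1[C@H](OC(=O)[C@@]2(C)O[C@H]2C)C=O | intermediate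
28 | alkenylchromium sulfonamidate (27 carrying CrCl(sulfonamidate ligand) in place of iodine, trivalent chromium, alkene geometry retained) | C=C1C(=O)O[C@H](/C=C(/C)[C@@H]2O[C@@H]2/C=C(/C(=O)OC)[Cr](Cl)N(c2c(C)cccc2C2=N[C@@H](C(C)C)CO2)S(C)(=O)=O)[C@H]1[C@H](OC(=O)[C@@]2(C)O[C@H]2C)C=O | intermediate
29 | CNP0291485.3, methyl (2R,3S,6R,7S,8S,9S,1(10)E,4Z)-2,3-epoxy-8-{[(2S,3S)-2,3-dimethyloxiran-2-yl]carbonyloxy}-9-hydroxygermacra-1(10),4,11(13)-trien-12,6-olid-14-oate | C=C1C(=O)O[C@@H]2/C=C(/C)[C@@H]3O[C@@H]3/C=C(/C(=O)OC)[C@H](O)[C@@H](OC(=O)[C@@]3(C)O[C@H]3C)[C@@H]12 | target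

**Totals**
- Total step count: 18.
- Longest linear sequence: 14 steps (steps 1–6, 10, 12–18).

**Three steps most likely to fail**

**Step 18 (the proposed new ring closure).**
- Risks: the C1=C10 geometry may be lost through an O-bound chromium allenolate or a linear α-ester vinyl radical. The iodide may simply be reduced. The ligand may fail to override the Felkin bias at C9.

**Step 10 (Mitsunobu inversion at a branched carbinol next to an allylic C7–H).**
- Risks: elimination to a diene, or retention through acyloxyphosphonium pathways.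
- Fallback: inversion by oxidation and reagent-controlled reduction instead of SN2 displacement. It sets out from 12.
- Dess–Martin periodinane (CH2Cl2, 0 °C) gives the C8 ketone F1.
- (S)-Me-CBS oxazaborolidine with catecholborane (toluene, −78 °C) reduces it to the C8 epimeric alcohol F2 (C8 = S).
- Yamaguchi esterification of F2 by 17 (2,4,6-trichlorobenzoyl chloride, Et3N, DMAP, toluene) proceeds with retention and rejoins the route at 18.

**Step 13 (Sharpless epoxidation of a Z allylic alcohol whose cis substituent is a branched alkenyl group, the slowest and least selective substrate class).**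
- Fallback: a non-directed organocatalytic dioxirane epoxidation, in which site selection comes from sterics and electronics rather than from titanium binding. It sets out from 22.
- TESCl/imidazole gives the triethylsilyl ether F3.
- Shi's glucose-derived N-aryl oxazolidinone ketone (the enantiomer matched to the 2R,3S oxirane) with KHSO5 and K2CO3 in buffered DME–H2O at 0 °C epoxidises the cis-disubstituted alkene of the conjugated diene. This gives the silylated epoxide F4.
- Brief treatment by HF·pyridine/pyridine at 0 °C removes the primary triethylsilyl group and leaves the tert-butyldimethylsilyl group in place. The route is rejoined at 23.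

**Further compounds**
F1 | step 10 | C8 ketone (from 12) | C=C1C(=O)O[C@H](/C=C(/C)I)[C@H]1C(=O)CO[Si](C)(C)C(C)(C)C
F2 | step 10 | C8 epimeric alcohol (C8 = S epimer of 12) | C=C1C(=O)O[C@H](/C=C(/C)I)[C@H]1[C@H](O)CO[Si](C)(C)C(C)(C)C
F3 | step 13 | triethylsilyl ether (of the C1 hydroxyl of 22) | C=C1C(=O)O[C@H](/C=C(/C)\C=C/CO[Si](CC)(CC)CC)[C@H]1[C@H](OC(=O)[C@@]2(C)O[C@H]2C)CO[Si](C)(C)C(C)(C)C
F4 | step 13 | silylated epoxide (C1 triethylsilyl ether of 23) | C=C1C(=O)O[C@H](/C=C(/C)[C@@H]2O[C@@H]2CO[Si](CC)(CC)CC)[C@H]1[C@H](OC(=O)[C@@]2(C)O[C@H]2C)CO[Si](C)(C)C(C)(C)C
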